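The data stem from a simulated flask from invented constants.

In the violet run the target falls from 22.9% at 4.00 min to 6.3% at 8.00 min, while the other capture product stays near 32.9%, so I ask of each new flask how long its target waits before the reading at 12 min.

| setting | violet | green | winter | spring | summer | dawn |
|---|---|---|---|---|---|---|
| substrate | 20 mM | 20 mM | 20 mM (fed, over 1.0 min) | 20 mM | 20 mM (fed, over 10 min) | 20 mM |
| second nucleophile | 14 mM | 21 mM | 14.0 mM | 14.0 mM (fed, over 10 min) | 14.0 mM | 14.0 mM |
| gas | 8.8 mM (held) | 8.8 mM (held) | 8.8 mM (held) | 8.8 mM (held) | 8.8 mM (held) | 8.8 mM (held) |
| remark | run made earlier | run made earlier | all else is in the flask from the start; the feed brings no volume worth counting | all else is in the flask from the start; the feed brings no volume worth counting | all else is in the flask from the start; the feed brings no volume worth counting | everything together at the start |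
| time |  |  | 12 min | 12 min | 12 min | 12 min |

- violet (time / min: target / %, other capture product / %): 0.500: 13.9, 17.0; 1.00: 25.5, 21.9; 1.50: 31.1, 26.4; 2.50: 33.3, 31.2; 4.00: 22.9, 32.5; 8.00: 6.3, 32.9
- green (time / s: target / %, other capture product / %): 10.0: 2.1, 8.4; 15.0: 5.0, 12.2; 25.0: 8.2, 18.6; 40.0: 14.6, 20.5; 80.0: 23.5, 31.8

(scatter of a reading: 1 percentage point)

- the best flask by share of target in target plus other capture product; "all alike" if 1.5 percentage points covers them all (winter / spring / summer / dawn / all alike)
- share of target in target plus other capture product at the end, winter
- share of target in target plus other capture product at the end, spring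
- share of target in target plus other capture product at the end, summer
- share of target in target plus other capture product at the end, dawn

- at the start none of the gas is in solution

I read the loss off that violet tail, as a first-order loss and with the scatter of the readings:

k_loss = ln(c_target, early / c_target, late) / time between = 0.323 min⁻¹

half-life = 2.15 min

This k_loss, the part of the standing target lost per minute of waiting, gives the part kept after a wait w:

kept = exp(−k_loss · w)

The first setting is the substrate feed. Target made at the end of the slow feed in summer waits 2.00 min, so the part kept is 0.525, about half. Target made at the end of the quick feed in winter waits 11.0 min, so the part kept is 0.0288, hardly any, far less than in summer.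

The second setting is the feed of second nucleophile. In spring the substrate goes in at the start, as in dawn, so I expect the same long wait, and the share (the selectivity) can move through a smaller amount of other capture product.

The third setting is the time: 12 min is 5.58 half-lives, longer than the slow feed.

Dawn is the violet recipe, so I carry the last violet reading forward and get target 1.73% and a share of 5.00%.

The forecast says “Summer delivers substrate late” and names summer, with 7.3% for winter, 28% for spring, 40% for summer and 4.2% for dawn, a little below my dawn figure.

The flasks give summer as best at 35.5%, with spring at 28.9%, winter at 6.74% and dawn at 4.88%.

    gas ⇌ first nucleophile, rate k1*(csat - [first nucleophile]) (kL = 0.0560 s⁻¹)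
    second nucleophile + intermediate → other capture product (k = 450 M⁻¹ s⁻¹)
    target → over-reaction product (k = 0.00600 s⁻¹)
    intermediate → side product (k = 0.230 s⁻¹)
    substrate → intermediate (k = 0.0130 s⁻¹)
    first nucleophile + intermediate → target (k = 1600 M⁻¹ s⁻¹)

Dawn holds 1.67% of side product, and with that step struck out its share reads 4.88%. In spring, with substrate down to 0.0410% at 10.0 min, the target of 4.46% reckons to 2.34% at 12 min, and spring holds 2.19%. Dawn read at 5.0 min holds target 18.5%, which reckons to 1.93% at 12 min, and dawn holds 1.72%.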